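**Retrosynthetic overview**
- The target is disconnected to (+)-lariciresinol 9-O-acetate: an acid-triggered quinone methide / intramolecular Friedel–Crafts closure forms the tetralin ring last and sets C1. The tetrahydrofuran oxygen is released as the free CH2OH on C3, so the acetate already sits on the C2 arm.
- (+)-Lariciresinol 9-O-acetate comes from (+)-lariciresinol by lipase acetylation of its only aliphatic OH. (+)-Lariciresinol comes from (−)-secoisolariciresinol by DDQ dehydrogenation to a p-quinone methide and 5-exo oxa-cyclisation (tetrahydrofuran ring, formed first).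
- (−)-Secoisolariciresinol comes from LiAlH4 reduction of an R,R bis-imide, made by oxidative homodimerisation of the (S)-valine-derived oxazolidinone imide of O-pivaloyl dihydroferulic acid. This sets both carbon stereocentres.
- Ring order: tetrahydrofuran (step 4), then tetrahydronaphthalene (step 6) at the expense of the tetrahydrofuran.

Assumption: lignan locants are used for intermediates (C7/C7' benzylic, C8/C8' methine, C9/C9' CH2O; unprimed is the half that ends up carrying the pendant aryl group) and tetralin locants C1–C4 for the target.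

**Step 1**
Reactants: 1 3-(4-hydroxy-3-methoxyphenyl)propanoic acid (dihydroferulic acid); 2 (S)-4-isopropyloxazolidin-2-one
Product: 4 (S)-4-isopropyl-3-[3-(3-methoxy-4-pivaloyloxyphenyl)propanoyl]oxazolidin-2-one, via mixed pivalic anhydride 3 (not isolated)
Conditions: PivCl (2.3 equiv), Et3N (4 equiv), THF, −20 → 0 °C, 1 h; then LiCl (1.1 equiv), 2 (1.05 equiv), rt, 12 h
Reagents that add atoms: pivaloyl chloride, CC(C)(C)C(Cl)=O
Why: One reagent O-acylates the phenol and activates the acid as its mixed pivalic anhydride, whose less hindered carbonyl is then attacked by the LiCl/Et3N-activated oxazolidinone (mixed-anhydride N-acylation of an Evans-type auxiliary); no new stereocentre.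

**Step 2**
Reactants: 4 (S)-4-isopropyl-3-[3-(3-methoxy-4-pivaloyloxyphenyl)propanoyl]oxazolidin-2-one (2 equiv)
Product: 6 (2R,3R)-1,4-bis[(S)-4-isopropyl-2-oxooxazolidin-3-yl]-2,3-bis(3-methoxy-4-pivaloyloxybenzyl)butane-1,4-dione, via lithium Z-enolate 5 (not isolated)
Conditions: LiN(iPr)2 (1.05 equiv), THF, −78 °C, 45 min; then TiCl4 (1.0 equiv, CH2Cl2 solution), −78 °C → rt, 4 h; aq. NH4Cl
Reagents that add atoms: none
Why: Oxidative homocoupling of a chelated Z-imide enolate: tetravalent titanium is reduced to trivalent titanium, and the two α-carbonyl radicals join on the face anti to the isopropyl group of each auxiliary, so both new centres are R (Evans-type auxiliary control); the aryl pivalates have no α-hydrogens and are too hindered to be attacked at −78 °C.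

**Step 3**
Reactants: 6 (2R,3R)-1,4-bis[(S)-4-isopropyl-2-oxooxazolidin-3-yl]-2,3-bis(3-methoxy-4-pivaloyloxybenzyl)butane-1,4-dione
Product: 7 (−)-secoisolariciresinol, (2R,3R)-2,3-bis(4-hydroxy-3-methoxybenzyl)butane-1,4-diol
Conditions: LiAlH4 (6 equiv), THF, 0 °C → rt, 3 h; aq. citric acid work-up (pH 4), EtOAc extraction
Reagents that add atoms: none
Why: Hydride reduction cleaves both exocyclic imide carbonyls to primary alcohols and removes both aryl pivalates reductively in the same flask, so no separate deprotection is needed; the two stereocentres are not enolised and are retained.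

**Step 4**
Reactants: 7 (−)-secoisolariciresinol
Product: 9 (+)-lariciresinol, 4-[(2S,3R,4R)-4-(4-hydroxy-3-methoxybenzyl)-3-(hydroxymethyl)tetrahydrofuran-2-yl]-2-methoxyphenol, via p-quinone methide 8 (not isolated)
Conditions: DDQ (0.8 equiv, added over 1 h), 1,4-dioxane, rt, 2 h; filter, chromatograph, recycle recovered 7
Reagents that add atoms: none
Why: Proposed new method: DDQ removes hydride from one 4-hydroxybenzyl CH2 through the phenol to give p-quinone methide 8, and the C9' hydroxyl adds to C7 in a 5-exo 1,6-oxa-Michael reaction (the ring-closing event of furan lignan biosynthesis), placing the aryl group trans to the neighbouring CH2OH (C7 = S), a configuration that is erased again in step 6; the closest known reaction type is DDQ benzylic oxidative cyclisation of p-hydroxy- or p-alkoxyphenyl alkanols to 2-aryltetrahydrofurans, and sub-stoichiometric DDQ is used to hold back a second oxidation.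

**Step 5**
Reactants: 9 (+)-lariciresinol
Product: 10 (+)-lariciresinol 9-O-acetate, [(2S,3R,4R)-4-(4-hydroxy-3-methoxybenzyl)-2-(4-hydroxy-3-methoxyphenyl)tetrahydrofuran-3-yl]methyl acetate
Conditions: immobilised Candida antarctica lipase B, vinyl acetate (5 equiv), THF, 40 °C, 24 h; filter
Reagents that add atoms: vinyl acetate, C=COC(C)=O
Why: Lipase-catalysed irreversible transesterification acylates the single primary aliphatic hydroxyl and leaves both phenols untouched; no stereocentre is affected.

**Step 6**
Reactants: 10 (+)-lariciresinol 9-O-acetate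
Product: 12 [(1S,2R,3R)-7-hydroxy-1-(4-hydroxy-3-methoxyphenyl)-3-(hydroxymethyl)-6-methoxy-1,2,3,4-tetrahydronaphthalen-2-yl]methyl acetate (target), via O-acetyl p-quinone methide 11 (not isolated)
Conditions: TsOH·H2O (10 mol %), (CF3)2CHOH/CH2Cl2 1:4, 0 °C → rt, 1 h; aq. NaHCO3
Reagents that add atoms: none
Why: Acid ionises the benzylic C7–O bond (assisted by the para-hydroxyl) to the quinone methide/benzylic cation 11, which is captured by the other guaiacyl ring at the position para to its methoxyl in an intramolecular Friedel–Crafts alkylation (the lariciresinol → isolariciresinol rearrangement, an isomerisation without by-product); a chair-like transition state with all three substituents pseudo-equatorial sets C1 as S (1,2-trans, 2,3-trans), and the former ring oxygen becomes the free C3–CH2OH while the acetate stays on the C2 arm.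

**Compound list**
1 | 3-(4-hydroxy-3-methoxyphenyl)propanoic acid (dihydroferulic acid) | COc1cc(CCC(=O)O)ccc1O | starting material
2 | (S)-4-isopropyloxazolidin-2-one | CC(C)[C@H]1COC(=O)N1 | starting material
3 | 3-(3-methoxy-4-pivaloyloxyphenyl)propanoic pivalic anhydride | COc1cc(CCC(=O)OC(=O)C(C)(C)C)ccc1OC(=O)C(C)(C)C | intermediate (not isolated)
4 | (S)-4-isopropyl-3-[3-(3-methoxy-4-pivaloyloxyphenyl)propanoyl]oxazolidin-2-one | COc1cc(CCC(=O)N2[C@@H](C(C)C)COC2=O)ccc1OC(=O)C(C)(C)C | intermediate
5 | lithium Z-enolate of 4 | COc1cc(C/C=C(\[O-])N2[C@@H](C(C)C)COC2=O)ccc1OC(=O)C(C)(C)C.[Li+] | intermediate (not isolated)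
6 | (2R,3R)-1,4-bis[(S)-4-isopropyl-2-oxooxazolidin-3-yl]-2,3-bis(3-methoxy-4-pivaloyloxybenzyl)butane-1,4-dione | O=C([C@H](Cc1ccc(OC(=O)C(C)(C)C)c(OC)c1)[C@@H](Cc1ccc(OC(=O)C(C)(C)C)c(OC)c1)C(=O)N1[C@@H](C(C)C)COC1=O)N1[C@@H](C(C)C)COC1=O | intermediate
7 | (−)-secoisolariciresinol, (2R,3R)-2,3-bis(4-hydroxy-3-methoxybenzyl)butane-1,4-diol | OC[C@H](Cc1ccc(O)c(OC)c1)[C@@H](Cc1ccc(O)c(OC)c1)CO | intermediate
8 | 4-[(2R,3R)-4-hydroxy-3-(4-hydroxy-3-methoxybenzyl)-2-(hydroxymethyl)butylidene]-2-methoxycyclohexa-2,5-dien-1-one (p-quinone methide of 7) | COC1=CC(=C[C@@H](CO)[C@H](CO)Cc2ccc(O)c(OC)c2)C=CC1=O | intermediate (not isolated)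
9 | (+)-lariciresinol, 4-[(2S,3R,4R)-4-(4-hydroxy-3-methoxybenzyl)-3-(hydroxymethyl)tetrahydrofuran-2-yl]-2-methoxyphenol | COc1cc(C[C@H]2CO[C@H](c3ccc(O)c(OC)c3)[C@H]2CO)ccc1O | intermediate
10 | (+)-lariciresinol 9-O-acetate | COc1cc(C[C@H]2CO[C@H](c3ccc(O)c(OC)c3)[C@H]2COC(C)=O)ccc1O | intermediate
11 | (2R,3R)-4-hydroxy-3-(4-hydroxy-3-methoxybenzyl)-2-[(3-methoxy-4-oxocyclohexa-2,5-dien-1-ylidene)methyl]butyl acetate (ring-opened p-quinone methide, O-protonated under the acid) | COC1=CC(=C[C@@H](COC(C)=O)[C@H](CO)Cc2ccc(O)c(OC)c2)C=CC1=O | intermediate (not isolated)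
12 | [(1S,2R,3R)-7-hydroxy-1-(4-hydroxy-3-methoxyphenyl)-3-(hydroxymethyl)-6-methoxy-1,2,3,4-tetrahydronaphthalen-2-yl]methyl acetate | COc1cc([C@H]2c3cc(O)c(OC)cc3C[C@@H](CO)[C@@H]2COC(C)=O)ccc1O | target

**Step count**
Total steps: 6. Longest linear sequence: 6 steps (1 → 4 → 6 → 7 → 9 → 10 → 12).

**Steps most likely to fail**

Step 2 (oxidative enolate dimerisation in the presence of aryl pivalates). The risk is acyl transfer from the pivalate to the enolate or Lewis-acid damage, which would lower yield and diastereoselectivity. The fallback sets out from 1 and carries the phenol as a benzyl ether. Selective phenoxide alkylation (BnBr, NaOH, aq. EtOH, reflux) gives 3-(4-benzyloxy-3-methoxyphenyl)propanoic acid F1. Acylation of 2 (PivCl, Et3N, LiCl, THF) gives (S)-3-[3-(4-benzyloxy-3-methoxyphenyl)propanoyl]-4-isopropyloxazolidin-2-one F2. The same enolate oxidation (LiN(iPr)2, then TiCl4 or CuCl2) gives (2R,3R)-2,3-bis(4-benzyloxy-3-methoxybenzyl)-1,4-bis[(S)-4-isopropyl-2-oxooxazolidin-3-yl]butane-1,4-dione F3. LiBH4 in THF/MeOH reduces it to (2R,3R)-2,3-bis(4-benzyloxy-3-methoxybenzyl)butane-1,4-diol F4, and hydrogenolysis (H2, 10% Pd on carbon, EtOAc/MeOH) comes back to the route at 7.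

Step 4 (mono-dehydrogenation of an unprotected bis-phenol diol). The risk is that 9 is oxidised further as fast as 7, so the yield is capped statistically, and phenol coupling may compete. The fallback sets out from 7 and drives the oxidation to completion: DDQ (2.2 equiv, dioxane) closes both rings to the cis-fused furofuran (+)-pinoresinol F5 with exo aryl groups. One benzylic C–O bond is then cleaved by controlled hydrogenolysis (H2 1 atm, 10% Pd on carbon, EtOAc/MeOH, stopped after one equivalent), which comes back to the route at 9. Over-reduced material is 7 and is recycled.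

Step 6 (Friedel–Crafts with the acetate in place). The risk is that the acetate carbonyl participates at the C7 cation and hands the acetyl group to the newly freed hydroxyl, giving the regioisomeric monoacetate; loss of H8 from 11 to a styrene would also erode C2. The fallback sets out from 9 and cyclises before the acetate is introduced. TFA/CH2Cl2 at 0 °C gives (+)-isolariciresinol F6, and Ac2O/pyridine gives (+)-isolariciresinol tetraacetate F7. Lipase-mediated alcoholysis (immobilised Candida antarctica lipase B, n-BuOH, t-BuOMe, 40 °C) is expected to remove the two aryl acetates and the less hindered C3–CH2OAc, leaving the hindered C2–CH2OAc, and so comes back to the route at 12. That regioselectivity is an expectation from sterics, not an established result.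

**Further compounds**
F1 | step 2 | 3-(4-benzyloxy-3-methoxyphenyl)propanoic acid | COc1cc(CCC(=O)O)ccc1OCc1ccccc1
F2 | step 2 | (S)-3-[3-(4-benzyloxy-3-methoxyphenyl)propanoyl]-4-isopropyloxazolidin-2-one | COc1cc(CCC(=O)N2[C@@H](C(C)C)COC2=O)ccc1OCc1ccccc1
F3 | step 2 | (2R,3R)-2,3-bis(4-benzyloxy-3-methoxybenzyl)-1,4-bis[(S)-4-isopropyl-2-oxooxazolidin-3-yl]butane-1,4-dione | O=C([C@H](Cc1ccc(OCc2ccccc2)c(OC)c1)[C@@H](Cc1ccc(OCc2ccccc2)c(OC)c1)C(=O)N1[C@@H](C(C)C)COC1=O)N1[C@@H](C(C)C)COC1=O
F4 | step 2 | (2R,3R)-2,3-bis(4-benzyloxy-3-methoxybenzyl)butane-1,4-diol | OC[C@H](Cc1ccc(OCc2ccccc2)c(OC)c1)[C@@H](Cc1ccc(OCc2ccccc2)c(OC)c1)CO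
F5 | step 4 | (+)-pinoresinol | COc1cc(ccc1O)[C@@H]1[C@H]2CO[C@@H]([C@H]2CO1)c1ccc(O)c(OC)c1
F6 | step 6 | (+)-isolariciresinol | COc1cc([C@H]2c3cc(O)c(OC)cc3C[C@@H](CO)[C@@H]2CO)ccc1O
F7 | step 6 | (+)-isolariciresinol tetraacetate | COc1cc([C@H]2c3cc(OC(C)=O)c(OC)cc3C[C@@H](COC(C)=O)[C@@H]2COC(C)=O)ccc1OC(C)=O
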